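**Plan**
Numbering: C1 (alkyne CH) to C15 (ethyl CH3); oxocane ring = O, C7, C8, C9, C10, C11, C12, C13; tetrahydrofuran ring = O, C6, C7, C8, C9.
Retrosynthetic cuts, in order: C1≡C2 and C3=C4 (enyne from an allyl group); C9–O and C10–Br (transannular bromoetherification of a C9=C10 oxocene by the C6 hydroxyl); C13–O and C12–Br (ring expansion); C9=C10 (ring-closing metathesis); C11–C12 (auxiliary-controlled allylation); O–C12 (Williamson ether); C7–C8 (allylation of glyceraldehyde acetonide).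
Enabling feature: in the oxocane the ring oxygen on C13 and the bromine on C12 are trans-vicinal, the signature of an anti opening at C12 of an epoxonium ion made of the ring oxygen, C12 and C13; that ion is reached from a seven-membered 2,3,6,7-tetrahydrooxepine (O, C7, C8, C9=C10, C11, C12) that carries C13 outside the ring as CH(OH)Et.
Forward order of rings: oxepene by metathesis, oxocene by the seven-to-eight ring expansion that takes C13 into the ring, tetrahydrofuran by bromoetherification (completing the 2,8-dioxabicyclo[5.2.1]decane); the enyne is finished last.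
Stereochemistry: C6 from (R)-glyceraldehyde acetonide; C7 by Felkin–Anh allylation; C12 by oxazolidinone-directed alkylation and C13 by chelation-controlled ketone reduction, both then inverted stereospecifically in the ring expansion; C9 and C10 by anti addition enforced by the C6–C7 tether; E-alkene by cross-metathesis.
Key step: step 9

Remark: (R)-2,3-O-isopropylideneglyceraldehyde 1 is taken as a commercial reagent and used freshly distilled.

Step 1
Reactants: 1 (R)-2,2-dimethyl-1,3-dioxolane-4-carbaldehyde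
Product: 2 (S)-1-[(R)-2,2-dimethyl-1,3-dioxolan-4-yl]but-3-en-1-ol
Conditions: Zn, allyl bromide, THF/sat. aq NH4Cl, 0 °C → rt
Reagents that add atoms: allyl bromide C=CCBr
Why: Barbier allylation in which the allylzinc reagent should add anti to the dioxolane C–O bond (Felkin–Anh), favouring the anti (7S) carbinol, the minor syn isomer being removed by chromatography.

Step 2
Reactants: 2 (S)-1-[(R)-2,2-dimethyl-1,3-dioxolan-4-yl]but-3-en-1-ol
Product: 3 2-{[(S)-1-[(R)-2,2-dimethyl-1,3-dioxolan-4-yl]but-3-en-1-yl]oxy}acetic acid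
Conditions: NaH, BrCH2CO2H, THF, 0 °C → rt; work-up at pH 4
Reagents that add atoms: bromoacetic acid OC(=O)CBr
Why: Williamson ether synthesis in which the alkoxide of 2 displaces bromide from bromoacetate at a primary carbon, so no stereocenter is touched.

Step 3
Reactants: 3 2-{[(S)-1-[(R)-2,2-dimethyl-1,3-dioxolan-4-yl]but-3-en-1-yl]oxy}acetic acid
Product: 5 (S)-4-benzyl-3-(2-{[(S)-1-[(R)-2,2-dimethyl-1,3-dioxolan-4-yl]but-3-en-1-yl]oxy}acetyl)oxazolidin-2-one, via mixed pivalic anhydride 4 (not isolated)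
Conditions: t-BuCOCl, Et3N, THF, −20 °C; then LiCl, (S)-4-benzyl-2-oxazolidinone, −20 °C → rt
Reagents that add atoms: pivaloyl chloride CC(C)(C)C(=O)Cl (atoms only in 4); (S)-4-benzyl-2-oxazolidinone O=C1N[C@@H](Cc2ccccc2)CO1
Why: N-Acylation of the oxazolidinone through the mixed anhydride under LiCl/Et3N activation is the standard way to attach an Evans auxiliary to an α-alkoxy acid.

Step 4
Reactants: 5 (S)-4-benzyl-3-(2-{[(S)-1-[(R)-2,2-dimethyl-1,3-dioxolan-4-yl]but-3-en-1-yl]oxy}acetyl)oxazolidin-2-one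
Product: 7 (S)-4-benzyl-3-[(R)-2-{[(S)-1-[(R)-2,2-dimethyl-1,3-dioxolan-4-yl]but-3-en-1-yl]oxy}pent-4-enoyl]oxazolidin-2-one, via sodium Z-enolate 6 (not isolated)
Conditions: NaN(SiMe3)2, THF, −78 °C; then allyl iodide, −78 → −45 °C
Reagents that add atoms: NaN(SiMe3)2 C[Si](C)(C)[N-][Si](C)(C)C.[Na+] (sodium only in 6); allyl iodide C=CCI
Why: Evans-type asymmetric alkylation of the chelated Z-enolate of a glycolate imide, in which allyl iodide should attack the face opposite to the benzyl group and set C12 as R.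

Step 5
Reactants: 7 (S)-4-benzyl-3-[(R)-2-{[(S)-1-[(R)-2,2-dimethyl-1,3-dioxolan-4-yl]but-3-en-1-yl]oxy}pent-4-enoyl]oxazolidin-2-one
Product: 8 (S)-4-benzyl-3-{[(2R,7S)-7-[(R)-2,2-dimethyl-1,3-dioxolan-4-yl]-2,3,6,7-tetrahydrooxepin-2-yl]carbonyl}oxazolidin-2-one
Conditions: second-generation Grubbs catalyst (5 mol %), CH2Cl2 (0.005 M), 40 °C
Reagents that add atoms: none
Why: Ring-closing metathesis of the two allyl arms flanking the ether oxygen should close the seven-membered cis-alkene readily, driven by loss of ethene.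

Step 6
Reactants: 8 (S)-4-benzyl-3-{[(2R,7S)-7-[(R)-2,2-dimethyl-1,3-dioxolan-4-yl]-2,3,6,7-tetrahydrooxepin-2-yl]carbonyl}oxazolidin-2-one
Product: 9 (2R,7S)-7-[(R)-2,2-dimethyl-1,3-dioxolan-4-yl]-N-methoxy-N-methyl-2,3,6,7-tetrahydrooxepine-2-carboxamide
Conditions: MeNH(OMe)·HCl, AlMe3, CH2Cl2, 0 °C → rt
Reagents that add atoms: N,O-dimethylhydroxylamine hydrochloride CNOC.Cl
Why: Aluminium amide transamidation (Weinreb amide formation) should cleave the auxiliary at the exocyclic carbonyl without epimerizing the α-alkoxy center.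

Step 7
Reactants: 9 (2R,7S)-7-[(R)-2,2-dimethyl-1,3-dioxolan-4-yl]-N-methoxy-N-methyl-2,3,6,7-tetrahydrooxepine-2-carboxamide
Product: 10 1-[(2R,7S)-7-[(R)-2,2-dimethyl-1,3-dioxolan-4-yl]-2,3,6,7-tetrahydrooxepin-2-yl]propan-1-one
Conditions: EtMgBr, THF, 0 °C; aq NH4Cl
Reagents that add atoms: ethylmagnesium bromide CC[Mg]Br
Why: Grignard addition to a Weinreb amide stops at the ketone because the magnesium chelate collapses only on work-up, which also protects C12 from enolization.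

Step 8
Reactants: 10 1-[(2R,7S)-7-[(R)-2,2-dimethyl-1,3-dioxolan-4-yl]-2,3,6,7-tetrahydrooxepin-2-yl]propan-1-one
Product: 11 (S)-1-[(2R,7S)-7-[(R)-2,2-dimethyl-1,3-dioxolan-4-yl]-2,3,6,7-tetrahydrooxepin-2-yl]propan-1-ol
Conditions: Zn(BH4)2, Et2O, −30 °C
Reagents that add atoms: none
Why: Chelation-controlled (Cram chelate) reduction in which zinc bridges the ketone and ring oxygens and hydride enters anti to C11, which should give the anti (erythro, 13S) alcohol.

Step 9
Reactants: 11 (S)-1-[(2R,7S)-7-[(R)-2,2-dimethyl-1,3-dioxolan-4-yl]-2,3,6,7-tetrahydrooxepin-2-yl]propan-1-ol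
Product: 14 (2R,3S,8S,Z)-3-bromo-8-[(R)-2,2-dimethyl-1,3-dioxolan-4-yl]-2-ethyl-3,4,7,8-tetrahydro-2H-oxocine, via secondary triflate 12 (not isolated), via bicyclic epoxonium triflate 13 (not isolated)
Conditions: Tf2O, 2,6-di-tert-butyl-4-methylpyridine, CH2Cl2, −78 → −20 °C; then Bu4NBr, −78 → 0 °C
Reagents that add atoms: trifluoromethanesulfonic anhydride O=S(=O)(OS(=O)(=O)C(F)(F)F)C(F)(F)F (atoms only in 12 and 13); tetrabutylammonium bromide CCCC[N+](CCCC)(CCCC)CCCC.[Br-]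
Why: Proposed new method: triflate 12 is made with a non-nucleophilic base so that the only nucleophile present is the ring oxygen, which is anti-periplanar to the C13–O bond in the reactive rotamer and should displace triflate with inversion at C13 to give the 1-oxoniabicyclo[5.1.0]oct-4-ene 13; bromide, added only after ionization, should then open the three-membered ring at the ring-fusion carbon C12 with inversion, so that the O–C12 bond breaks, C13 enters the ring and the oxepene becomes the oxocene. The closest known reaction type is the rearrangement–ring expansion of cyclic ethers that carry a sulfonate on the exocyclic α-carbon (tetrahydrofuran to tetrahydropyran and tetrahydropyran to oxepane with Zn(OAc)2), which runs through the same kind of epoxonium ion and is extended here to the seven-to-eight case and to bromide as the terminating nucleophile. The only ring closed is the transient oxirane ring (3-exo-tet); the oxocene arises by cleavage of its fusion bond and not by an eight-membered closure. Both stereocenters follow from the mechanism, C13 going from S to R and C12 from R to S by two successive inversions, so that the trans C12–Br/C13–O arrangement and the trans relation of the C7 and C13 substituents across the ring oxygen are fixed by the erythro stereochemistry of 11. The step needs participation to outrun direct bromide displacement at C13 and needs attack at C12 and not at C13: the first is secured by forming the epoxonium ion before any bromide is present, the second is expected by analogy with the lower homologues, where cleavage of the endocyclic fusion bond releases the strain of both rings, while the pseudo-equatorial cis-2,7 substituents keep the dioxolane oxygens away from C13.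

Step 10
Reactants: 14 (2R,3S,8S,Z)-3-bromo-8-[(R)-2,2-dimethyl-1,3-dioxolan-4-yl]-2-ethyl-3,4,7,8-tetrahydro-2H-oxocine
Product: 15 (R)-1-[(2R,3S,8S,Z)-3-bromo-2-ethyl-3,4,7,8-tetrahydro-2H-oxocin-8-yl]ethane-1,2-diol
Conditions: pyridinium p-toluenesulfonate, MeOH, 40 °C
Reagents that add atoms: none
Why: Acid-catalysed transketalization to methanol should remove the terminal isopropylidene group under conditions to which the secondary bromide and the ring ether are inert.

Step 11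
Reactants: 15 (R)-1-[(2R,3S,8S,Z)-3-bromo-2-ethyl-3,4,7,8-tetrahydro-2H-oxocin-8-yl]ethane-1,2-diol
Product: 17 (2R,3S,8S,Z)-3-bromo-2-ethyl-8-[(R)-oxiran-2-yl]-3,4,7,8-tetrahydro-2H-oxocine, via primary arenesulfonate 16 (not isolated)
Conditions: NaH, 1-(2,4,6-triisopropylbenzenesulfonyl)imidazole, THF, 0 °C → rt
Reagents that add atoms: 1-(2,4,6-triisopropylbenzenesulfonyl)imidazole CC(C)c1cc(C(C)C)c(S(=O)(=O)n2ccnc2)c(C(C)C)c1 (atoms only in 16)
Why: Selective sulfonylation of the primary alkoxide by the hindered sulfonyl imidazole followed by intramolecular Williamson closure (3-exo-tet) should give the terminal epoxide with the C6–O bond, and so the R configuration, untouched.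

Step 12
Reactants: 17 (2R,3S,8S,Z)-3-bromo-2-ethyl-8-[(R)-oxiran-2-yl]-3,4,7,8-tetrahydro-2H-oxocine
Product: 18 (R)-1-[(2R,3S,8S,Z)-3-bromo-2-ethyl-3,4,7,8-tetrahydro-2H-oxocin-8-yl]but-3-en-1-ol
Conditions: CH2=CHMgBr, CuI (10 mol %), THF, −40 → −20 °C
Reagents that add atoms: vinylmagnesium bromide C=C[Mg]Br
Why: Copper-catalysed Grignard opening of a terminal epoxide occurs at the unsubstituted carbon, and at this temperature the secondary alkyl bromide should not couple.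

Step 13
Reactants: 18 (R)-1-[(2R,3S,8S,Z)-3-bromo-2-ethyl-3,4,7,8-tetrahydro-2H-oxocin-8-yl]but-3-en-1-ol
Product: 19 (1S,3R,4S,6S,7S,9R)-9-allyl-4,6-dibromo-3-ethyl-2,8-dioxabicyclo[5.2.1]decane
Conditions: NBS, CH2Cl2, 0 °C, dark
Reagents that add atoms: N-bromosuccinimide O=C1CCC(=O)N1Br
Why: Transannular bromoetherification (5-exo) in which the C6 hydroxyl can reach C9 only from the ring face that carries C6 and bromine is delivered anti to C10, which should give 9S,10S, the cis-disubstituted ring alkene being more nucleophilic than the terminal one.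

Step 14
Reactants: 19 (1S,3R,4S,6S,7S,9R)-9-allyl-4,6-dibromo-3-ethyl-2,8-dioxabicyclo[5.2.1]decane
Product: 20 (E)-4-[(1S,3R,4S,6S,7S,9R)-4,6-dibromo-3-ethyl-2,8-dioxabicyclo[5.2.1]decan-9-yl]but-2-enal
Conditions: crotonaldehyde (10 equiv), second-generation Grubbs catalyst (5 mol %), CH2Cl2, 40 °C
Reagents that add atoms: (E)-but-2-enal C/C=C/C=O
Why: Olefin cross-metathesis of a terminal alkene with excess crotonaldehyde should give the E-enal under thermodynamic control.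

Step 15
Reactants: 20 (E)-4-[(1S,3R,4S,6S,7S,9R)-4,6-dibromo-3-ethyl-2,8-dioxabicyclo[5.2.1]decan-9-yl]but-2-enal
Product: 21 (1S,3R,4S,6S,7S,9R)-4,6-dibromo-3-ethyl-9-[(E)-pent-2-en-4-yn-1-yl]-2,8-dioxabicyclo[5.2.1]decane
Conditions: Me3SiCHN2, LiN(iPr)2, THF, −78 → 0 °C
Reagents that add atoms: trimethylsilyldiazomethane C[Si](C)(C)C=[N+]=[N-]
Why: Colvin rearrangement in which lithiated trimethylsilyldiazomethane adds to the aldehyde and loss of silanolate and dinitrogen gives an alkylidene carbene that rearranges to the terminal alkyne, leaving the E-alkene intact.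

**Compound list**
1 | (R)-2,2-dimethyl-1,3-dioxolane-4-carbaldehyde | O=C[C@H]1COC(C)(C)O1 | starting material
2 | (S)-1-[(R)-2,2-dimethyl-1,3-dioxolan-4-yl]but-3-en-1-ol | C=CC[C@H](O)[C@H]1COC(C)(C)O1 | intermediate
3 | 2-{[(S)-1-[(R)-2,2-dimethyl-1,3-dioxolan-4-yl]but-3-en-1-yl]oxy}acetic acid | C=CC[C@H](OCC(=O)O)[C@H]1COC(C)(C)O1 | intermediate
4 | mixed anhydride of 3 and pivalic acid | C=CC[C@H](OCC(=O)OC(=O)C(C)(C)C)[C@H]1COC(C)(C)O1 | intermediate (not isolated)
5 | (S)-4-benzyl-3-(2-{[(S)-1-[(R)-2,2-dimethyl-1,3-dioxolan-4-yl]but-3-en-1-yl]oxy}acetyl)oxazolidin-2-one | C=CC[C@H](OCC(=O)N1[C@@H](Cc2ccccc2)COC1=O)[C@H]3COC(C)(C)O3 | intermediate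
6 | sodium Z-enolate of 5 | C=CC[C@H](O/C=C(\[O-])N1[C@@H](Cc2ccccc2)COC1=O)[C@H]3COC(C)(C)O3.[Na+] | intermediate (not isolated)
7 | (S)-4-benzyl-3-[(R)-2-{[(S)-1-[(R)-2,2-dimethyl-1,3-dioxolan-4-yl]but-3-en-1-yl]oxy}pent-4-enoyl]oxazolidin-2-one | C=CC[C@H](O[C@H](CC=C)C(=O)N1[C@@H](Cc2ccccc2)COC1=O)[C@H]3COC(C)(C)O3 | intermediate
8 | (S)-4-benzyl-3-{[(2R,7S)-7-[(R)-2,2-dimethyl-1,3-dioxolan-4-yl]-2,3,6,7-tetrahydrooxepin-2-yl]carbonyl}oxazolidin-2-one | O=C(N1[C@@H](Cc2ccccc2)COC1=O)[C@H]3C/C=C\C[C@H](O3)[C@H]4COC(C)(C)O4 | intermediate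
9 | (2R,7S)-7-[(R)-2,2-dimethyl-1,3-dioxolan-4-yl]-N-methoxy-N-methyl-2,3,6,7-tetrahydrooxepine-2-carboxamide | CON(C)C(=O)[C@H]1C/C=C\C[C@H](O1)[C@H]2COC(C)(C)O2 | intermediate
10 | 1-[(2R,7S)-7-[(R)-2,2-dimethyl-1,3-dioxolan-4-yl]-2,3,6,7-tetrahydrooxepin-2-yl]propan-1-one | CCC(=O)[C@H]1C/C=C\C[C@H](O1)[C@H]2COC(C)(C)O2 | intermediate
11 | (S)-1-[(2R,7S)-7-[(R)-2,2-dimethyl-1,3-dioxolan-4-yl]-2,3,6,7-tetrahydrooxepin-2-yl]propan-1-ol | CC[C@H](O)[C@H]1C/C=C\C[C@H](O1)[C@H]2COC(C)(C)O2 | intermediate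
12 | (S)-1-[(2R,7S)-7-[(R)-2,2-dimethyl-1,3-dioxolan-4-yl]-2,3,6,7-tetrahydrooxepin-2-yl]propyl trifluoromethanesulfonate | CC[C@H](OS(=O)(=O)C(F)(F)F)[C@H]1C/C=C\C[C@H](O1)[C@H]2COC(C)(C)O2 | intermediate (not isolated)
13 | (2S,7R,8R,Z)-2-[(R)-2,2-dimethyl-1,3-dioxolan-4-yl]-8-ethyl-1-oxoniabicyclo[5.1.0]oct-4-ene trifluoromethanesulfonate | CC[C@H]1[O+]2[C@@H]1C/C=C\C[C@H]2[C@H]3COC(C)(C)O3.[O-]S(=O)(=O)C(F)(F)F | intermediate (not isolated)
14 | (2R,3S,8S,Z)-3-bromo-8-[(R)-2,2-dimethyl-1,3-dioxolan-4-yl]-2-ethyl-3,4,7,8-tetrahydro-2H-oxocine | CC[C@H]1O[C@@H](C/C=C\C[C@@H]1Br)[C@H]2COC(C)(C)O2 | intermediate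
15 | (R)-1-[(2R,3S,8S,Z)-3-bromo-2-ethyl-3,4,7,8-tetrahydro-2H-oxocin-8-yl]ethane-1,2-diol | CC[C@H]1O[C@@H](C/C=C\C[C@@H]1Br)[C@H](O)CO | intermediate
16 | (R)-2-[(2R,3S,8S,Z)-3-bromo-2-ethyl-3,4,7,8-tetrahydro-2H-oxocin-8-yl]-2-hydroxyethyl 2,4,6-triisopropylbenzenesulfonate | CC[C@H]1O[C@@H](C/C=C\C[C@@H]1Br)[C@H](O)COS(=O)(=O)c2c(C(C)C)cc(C(C)C)cc2C(C)C | intermediate (not isolated)
17 | (2R,3S,8S,Z)-3-bromo-2-ethyl-8-[(R)-oxiran-2-yl]-3,4,7,8-tetrahydro-2H-oxocine | CC[C@H]1O[C@@H](C/C=C\C[C@@H]1Br)[C@H]2CO2 | intermediate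
18 | (R)-1-[(2R,3S,8S,Z)-3-bromo-2-ethyl-3,4,7,8-tetrahydro-2H-oxocin-8-yl]but-3-en-1-ol | CC[C@H]1O[C@@H](C/C=C\C[C@@H]1Br)[C@H](O)CC=C | intermediate
19 | (1S,3R,4S,6S,7S,9R)-9-allyl-4,6-dibromo-3-ethyl-2,8-dioxabicyclo[5.2.1]decane | C=CC[C@H]1O[C@H]2C[C@@H]1O[C@H](CC)[C@@H](Br)C[C@@H]2Br | intermediate
20 | (E)-4-[(1S,3R,4S,6S,7S,9R)-4,6-dibromo-3-ethyl-2,8-dioxabicyclo[5.2.1]decan-9-yl]but-2-enal | O=C/C=C/C[C@H]1O[C@H]2C[C@@H]1O[C@H](CC)[C@@H](Br)C[C@@H]2Br | intermediate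
21 | (1S,3R,4S,6S,7S,9R)-4,6-dibromo-3-ethyl-9-[(E)-pent-2-en-4-yn-1-yl]-2,8-dioxabicyclo[5.2.1]decane | C#C/C=C/C[C@H]1O[C@H]2C[C@@H]1O[C@H](CC)[C@@H](Br)C[C@@H]2Br | target

**Step count and risks**
Total steps: 15. Longest linear sequence: 15 steps (from 1).

Steps most likely to fail:

1. Step 9. Bromide may displace the triflate directly at C13 before the ring oxygen takes part, the epoxonium ion may be opened at the exocyclic carbon C13 (return to a seven-membered ring), or a dioxolane oxygen may capture C13. Fallback (from 2, back at 14): the oxocene would be closed directly as an eight-membered ring with the ether oxygen on C13 from the start. The alkoxide of 2 (NaH, THF) would displace bromide from (S)-2-bromobutanoic acid with inversion to give (R)-2-{[(S)-1-[(R)-2,2-dimethyl-1,3-dioxolan-4-yl]but-3-en-1-yl]oxy}butanoic acid F1. Reduction with LiAlH4 would give (R)-2-{[(S)-1-[(R)-2,2-dimethyl-1,3-dioxolan-4-yl]but-3-en-1-yl]oxy}butan-1-ol F2, and Dess–Martin oxidation the aldehyde (R)-2-{[(S)-1-[(R)-2,2-dimethyl-1,3-dioxolan-4-yl]but-3-en-1-yl]oxy}butanal F3. Chelation-controlled allylation (MgBr2·OEt2, allyltributylstannane, CH2Cl2, −78 °C) should give the syn alcohol (4R,5R)-5-{[(S)-1-[(R)-2,2-dimethyl-1,3-dioxolan-4-yl]but-3-en-1-yl]oxy}hept-1-en-4-ol F4. Ring-closing metathesis (second-generation Grubbs catalyst, CH2Cl2, 40 °C) should give (2R,3R,8S,Z)-8-[(R)-2,2-dimethyl-1,3-dioxolan-4-yl]-2-ethyl-3,4,7,8-tetrahydro-2H-oxocin-3-ol F5. Bromination with inversion at C12 (CBr4, P(n-C8H17)3, toluene, 70 °C) would then give 14.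

2. Step 13. The bromonium ion may form on the terminal alkene instead of the ring alkene, or the hydroxyl may attack C10 (6-endo) instead of C9. Fallback (from 18, back at 21): the enyne would be completed before any bromonium chemistry, so that the ring alkene is the only electron-rich alkene left. Cross-metathesis of 18 with crotonaldehyde (second-generation Grubbs catalyst) would give (R,E)-5-[(2R,3S,8S,Z)-3-bromo-2-ethyl-3,4,7,8-tetrahydro-2H-oxocin-8-yl]-5-hydroxypent-2-enal F6. Colvin homologation (Me3SiCHN2, LiN(iPr)2, THF, −78 °C) would give (R,E)-1-[(2R,3S,8S,Z)-3-bromo-2-ethyl-3,4,7,8-tetrahydro-2H-oxocin-8-yl]hex-3-en-5-yn-1-ol F7. Transannular bromoetherification of F7 with 2,4,4,6-tetrabromocyclohexa-2,5-dienone in CH2Cl2 would give 21 directly.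

3. Step 15. The lithiated reagent may cause loss of HBr from the β-bromo ethers, or the carbene rearrangement may stay incomplete. Fallback (from 19, back at 21): the enyne would be built without strong base. Ozonolysis of 19 (O3, CH2Cl2, −78 °C; PPh3) would give 2-[(1S,3R,4S,6S,7S,9R)-4,6-dibromo-3-ethyl-2,8-dioxabicyclo[5.2.1]decan-9-yl]acetaldehyde F8. Takai iodo-olefination (CrCl2, CHI3, THF) would give (1S,3R,4S,6S,7S,9R)-4,6-dibromo-3-ethyl-9-[(E)-3-iodoprop-2-en-1-yl]-2,8-dioxabicyclo[5.2.1]decane F9. Sonogashira coupling with trimethylsilylacetylene (PdCl2(PPh3)2, CuI, iPr2NH) would give trimethyl{(E)-5-[(1S,3R,4S,6S,7S,9R)-4,6-dibromo-3-ethyl-2,8-dioxabicyclo[5.2.1]decan-9-yl]pent-3-en-1-yn-1-yl}silane F10. Desilylation with K2CO3 in MeOH would give 21.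

**Further compounds**
F1 | step 9 | (R)-2-{[(S)-1-[(R)-2,2-dimethyl-1,3-dioxolan-4-yl]but-3-en-1-yl]oxy}butanoic acid | CC[C@@H](O[C@@H](CC=C)[C@H]1COC(C)(C)O1)C(=O)O
F2 | step 9 | (R)-2-{[(S)-1-[(R)-2,2-dimethyl-1,3-dioxolan-4-yl]but-3-en-1-yl]oxy}butan-1-ol | CC[C@@H](O[C@@H](CC=C)[C@H]1COC(C)(C)O1)CO
F3 | step 9 | (R)-2-{[(S)-1-[(R)-2,2-dimethyl-1,3-dioxolan-4-yl]but-3-en-1-yl]oxy}butanal | CC[C@@H](O[C@@H](CC=C)[C@H]1COC(C)(C)O1)C=O
F4 | step 9 | (4R,5R)-5-{[(S)-1-[(R)-2,2-dimethyl-1,3-dioxolan-4-yl]but-3-en-1-yl]oxy}hept-1-en-4-ol | CC[C@@H](O[C@@H](CC=C)[C@H]1COC(C)(C)O1)[C@H](O)CC=C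
F5 | step 9 | (2R,3R,8S,Z)-8-[(R)-2,2-dimethyl-1,3-dioxolan-4-yl]-2-ethyl-3,4,7,8-tetrahydro-2H-oxocin-3-ol | CC[C@H]1O[C@@H](C/C=C\C[C@H]1O)[C@H]2COC(C)(C)O2
F6 | step 13 | (R,E)-5-[(2R,3S,8S,Z)-3-bromo-2-ethyl-3,4,7,8-tetrahydro-2H-oxocin-8-yl]-5-hydroxypent-2-enal | CC[C@H]1O[C@@H](C/C=C\C[C@@H]1Br)[C@H](O)C/C=C/C=O
F7 | step 13 | (R,E)-1-[(2R,3S,8S,Z)-3-bromo-2-ethyl-3,4,7,8-tetrahydro-2H-oxocin-8-yl]hex-3-en-5-yn-1-ol | CC[C@H]1O[C@@H](C/C=C\C[C@@H]1Br)[C@H](O)C/C=C/C#C
F8 | step 15 | 2-[(1S,3R,4S,6S,7S,9R)-4,6-dibromo-3-ethyl-2,8-dioxabicyclo[5.2.1]decan-9-yl]acetaldehyde | O=CC[C@H]1O[C@H]2C[C@@H]1O[C@H](CC)[C@@H](Br)C[C@@H]2Br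
F9 | step 15 | (1S,3R,4S,6S,7S,9R)-4,6-dibromo-3-ethyl-9-[(E)-3-iodoprop-2-en-1-yl]-2,8-dioxabicyclo[5.2.1]decane | I/C=C/C[C@H]1O[C@H]2C[C@@H]1O[C@H](CC)[C@@H](Br)C[C@@H]2Br
F10 | step 15 | trimethyl{(E)-5-[(1S,3R,4S,6S,7S,9R)-4,6-dibromo-3-ethyl-2,8-dioxabicyclo[5.2.1]decan-9-yl]pent-3-en-1-yn-1-yl}silane | C[Si](C)(C)C#C/C=C/C[C@H]1O[C@H]2C[C@@H]1O[C@H](CC)[C@@H](Br)C[C@@H]2Br
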